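**Retrosynthetic overview**
- The target comes from fluoride desilylation of its 2′,5′‑bis‑silyl ether, which comes from syn‑hydration of a 3‑aryl‑2H‑chromene (isoflav‑3‑ene) by reagent‑controlled asymmetric hydroboration/oxidation; C3 and C4 are set together.
- The isoflav‑3‑ene comes from Suzuki union of 3‑bromo‑6,7,8‑trimethoxy‑2H‑chromene with a bis‑silylated bromohydroquinone made from 2,3‑dimethoxybenzoquinone (ring B is bought intact).
- The bromochromene comes from a one‑flask Moore rearrangement / oxa‑6π cascade of the dimethyl squarate adduct of 2‑bromopent‑1‑en‑4‑yne.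
- Ring order: A (benzoquinone) and then C (pyran) are both formed in that single operation; B is attached last.

Assumption: 1, 2, 4 and 10 are bought; monoisopinocampheylborane (IpcBH2) is made beforehand from (+)‑α‑pinene and used as a reagent; simple reagents are named in the steps and not numbered.

Step 1
Reactants: 1 2,3‑dibromoprop‑1‑ene; 2 ethynylmagnesium bromide
Product: 3 2‑bromopent‑1‑en‑4‑yne
Conditions: 2 (1.5 equiv), CuCl (5 mol%), THF, 0 to 40 °C
Reagents that add atoms: none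
Why: Copper‑catalysed allyl–alkynyl Grignard cross‑coupling displaces only the allylic bromide (the vinylic C–Br is inert), giving the skipped enyne with no stereocentre.

Step 2
Reactants: 3 2‑bromopent‑1‑en‑4‑yne; 4 dimethyl squarate
Product: 6 4‑(4‑bromopent‑4‑en‑1‑yn‑1‑yl)‑4‑hydroxy‑2,3‑dimethoxycyclobut‑2‑en‑1‑one (racemic), via lithium acetylide 5 (not isolated)
Conditions: LDA (1.05 equiv), THF, −78 °C; cannulate into 4 (1.1 equiv), THF, −78 °C; NH4Cl (aq)
Reagents that add atoms: lithium diisopropylamide, CC(C)[N-]C(C)C.[Li+] (Li of intermediate 5 only)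
Why: 1,2‑addition of a lithium acetylide to one carbonyl of the squarate (Liebeskind–Moore squarate addition) gives the 4‑alkynyl‑4‑hydroxycyclobutenone, whose single racemic stereocentre is destroyed in step 3.

Step 3
Reactants: 6 4‑(4‑bromopent‑4‑en‑1‑yn‑1‑yl)‑4‑hydroxy‑2,3‑dimethoxycyclobut‑2‑en‑1‑one
Product: 9 3‑bromo‑6,7,8‑trimethoxy‑2H‑chromene, via allylquinone 7 (not isolated), via chromenol 8 (not isolated)
Conditions: p‑xylene (0.02 M), 138 °C, 1 h, Ar; Et3N (0.5 equiv), 100 °C, 2 h; evaporate; K2CO3, MeI, DMF, rt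
Reagents that add atoms: iodomethane, CI
Why: Proposed new method: thermal 4π ring opening of 6 to an alkynyl vinylketene, diradical ring closure and H transfer give quinone 7 (Moore rearrangement), whose allylic CH2 then tautomerises under base to an o‑quinone methide that closes by oxa‑6π electrocyclisation to chromenol 8 (closest known types: Moore 4‑alkynyl‑4‑hydroxycyclobutenone → benzoquinone synthesis and the base‑induced allyl/prenylquinone → 2H‑chromen‑6‑ol isomerisation), and in situ Williamson methylation caps the 6‑OH; no stereocentre.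

Step 4
Reactants: 10 2,3‑dimethoxy‑1,4‑benzoquinone
Product: 12 5‑bromo‑2,3‑dimethoxy‑1,4‑benzoquinone, via dibromide 11 (not isolated)
Conditions: Br2 (1.0 equiv), CHCl3, 0 °C; then NaOAc, AcOH, 50 °C
Reagents that add atoms: bromine, BrBr
Why: Bromine addition across the unsubstituted quinone C=C followed by dehydrobromination (addition–elimination bromination of a quinone) gives the monobromoquinone.

Step 5
Reactants: 12 5‑bromo‑2,3‑dimethoxy‑1,4‑benzoquinone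
Product: 14 1‑bromo‑2,5‑bis(tert‑butyldimethylsilyloxy)‑3,4‑dimethoxybenzene, via bromohydroquinone 13 (not isolated)
Conditions: Na2S2O4, EtOAc/H2O, rt; then TBSOTf (2.5 equiv), 2,6‑lutidine, CH2Cl2, 0 °C to rt
Reagents that add atoms: tert‑butyldimethylsilyl triflate, CC(C)(C)[Si](C)(C)OS(=O)(=O)C(F)(F)F
Why: Reductive silylation (dithionite reduction, then O‑silylation) masks both hydroquinone oxygens, so that a free 2′‑OH never sits beside the chromene or the later benzylic alcohol, where it would close to a pterocarpan.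

Step 6
Reactants: 14 1‑bromo‑2,5‑bis(tert‑butyldimethylsilyloxy)‑3,4‑dimethoxybenzene; 9 3‑bromo‑6,7,8‑trimethoxy‑2H‑chromene
Product: 16 3‑[2,5‑bis(tert‑butyldimethylsilyloxy)‑3,4‑dimethoxyphenyl]‑6,7,8‑trimethoxy‑2H‑chromene, via arylboronate 15 (not isolated)
Conditions: 14, B2pin2 (1.1 equiv), Pd(dppf)Cl2 (3 mol%), KOAc, dioxane, 90 °C; then 9, SPhos Pd G2 (3 mol%), K3PO4, H2O (5 equiv), 80 °C
Reagents that add atoms: bis(pinacolato)diboron, CC1(C)OB(OC1(C)C)B1OC(C)(C)C(C)(C)O1 (Bpin of intermediate 15 only)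
Why: One‑pot Miyaura borylation / Suzuki–Miyaura coupling joins the hindered aryl boronate to the alkenyl bromide (a bulky biarylphosphine is used for the ortho‑siloxy partner), giving the isoflav‑3‑ene with no stereocentre.

Step 7
Reactants: 16 3‑[2,5‑bis(tert‑butyldimethylsilyloxy)‑3,4‑dimethoxyphenyl]‑6,7,8‑trimethoxy‑2H‑chromene
Product: 18 (3S,4R)‑3‑[2,5‑bis(tert‑butyldimethylsilyloxy)‑3,4‑dimethoxyphenyl]‑6,7,8‑trimethoxychroman‑4‑ol, via organoborane 17 (not isolated)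
Conditions: IpcBH2 from (+)‑α‑pinene (2 equiv), THF, −25 to 0 °C, 48 h; then NaBO3·4H2O, THF/H2O, rt
Reagents that add atoms: monoisopinocampheylborane, C[C@H]1[C@H](B)C[C@@H]2C[C@H]1C2(C)C (H at C3 of 18; B and Ipc of intermediate 17 only); sodium perborate, [Na+].[Na+].O[B-]1(O)OO[B-](O)(O)OO1
Why: Brown asymmetric hydroboration–oxidation adds H to C3 and B to the less hindered C4 on the same face and oxidises C–B with retention, so aryl and OH end up trans, and the (+)‑α‑pinene‑derived reagent is chosen for the (3S,4R) face by analogy with its conversion of 1‑arylcycloalkenes into (1S,2R)‑trans‑2‑arylcycloalkanols.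

Step 8
Reactants: 18 (3S,4R)‑3‑[2,5‑bis(tert‑butyldimethylsilyloxy)‑3,4‑dimethoxyphenyl]‑6,7,8‑trimethoxychroman‑4‑ol
Product: 19 (3S,4R)‑3‑(2,5‑dihydroxy‑3,4‑dimethoxyphenyl)‑6,7,8‑trimethoxychroman‑4‑ol
Conditions: TBAF (2.2 equiv), AcOH (2.4 equiv), THF, 0 °C, Ar; Na2S2O4 (aq) wash
Reagents that add atoms: none
Why: Buffered fluoride desilylation frees the hydroquinone under near‑neutral, oxygen‑free conditions that neither ionise the benzylic C4–OH (no pterocarpan closure) nor touch either stereocentre.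

**Compound list**
1 | 2,3‑dibromoprop‑1‑ene | C=C(Br)CBr | starting material
2 | ethynylmagnesium bromide | C#C[Mg]Br | starting material
3 | 2‑bromopent‑1‑en‑4‑yne | C=C(Br)CC#C | intermediate
4 | dimethyl squarate (3,4‑dimethoxycyclobut‑3‑ene‑1,2‑dione) | COC1=C(OC)C(=O)C1=O | starting material
5 | lithium 4‑bromopent‑4‑en‑1‑yn‑1‑ide | [Li]C#CCC(Br)=C | intermediate (not isolated)
6 | 4‑(4‑bromopent‑4‑en‑1‑yn‑1‑yl)‑4‑hydroxy‑2,3‑dimethoxycyclobut‑2‑en‑1‑one, racemic | COC1=C(OC)C(O)(C#CCC(Br)=C)C1=O | intermediate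
7 | 2‑(2‑bromoprop‑2‑en‑1‑yl)‑5,6‑dimethoxy‑1,4‑benzoquinone | COC1=C(OC)C(=O)C(CC(Br)=C)=CC1=O | intermediate (not isolated)
8 | 3‑bromo‑7,8‑dimethoxy‑2H‑chromen‑6‑ol | COc1c(O)cc2C=C(Br)COc2c1OC | intermediate (not isolated)
9 | 3‑bromo‑6,7,8‑trimethoxy‑2H‑chromene | COc1cc2C=C(Br)COc2c(OC)c1OC | intermediate
10 | 2,3‑dimethoxy‑1,4‑benzoquinone | COC1=C(OC)C(=O)C=CC1=O | starting material
11 | rac‑trans‑5,6‑dibromo‑2,3‑dimethoxycyclohex‑2‑ene‑1,4‑dione | COC1=C(OC)C(=O)[C@H](Br)[C@@H](Br)C1=O | intermediate (not isolated)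
12 | 5‑bromo‑2,3‑dimethoxy‑1,4‑benzoquinone | COC1=C(OC)C(=O)C(Br)=CC1=O | intermediate
13 | 5‑bromo‑2,3‑dimethoxybenzene‑1,4‑diol | COc1c(O)cc(Br)c(O)c1OC | intermediate (not isolated)
14 | 1‑bromo‑2,5‑bis(tert‑butyldimethylsilyloxy)‑3,4‑dimethoxybenzene | COc1c(O[Si](C)(C)C(C)(C)C)cc(Br)c(O[Si](C)(C)C(C)(C)C)c1OC | intermediate
15 | 2‑[2,5‑bis(tert‑butyldimethylsilyloxy)‑3,4‑dimethoxyphenyl]‑4,4,5,5‑tetramethyl‑1,3,2‑dioxaborolane | COc1c(O[Si](C)(C)C(C)(C)C)cc(B2OC(C)(C)C(C)(C)O2)c(O[Si](C)(C)C(C)(C)C)c1OC | intermediate (not isolated)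
16 | 3‑[2,5‑bis(tert‑butyldimethylsilyloxy)‑3,4‑dimethoxyphenyl]‑6,7,8‑trimethoxy‑2H‑chromene | COc1c(O[Si](C)(C)C(C)(C)C)cc(C2=Cc3cc(OC)c(OC)c(OC)c3OC2)c(O[Si](C)(C)C(C)(C)C)c1OC | intermediate
17 | [(3S,4R)‑3‑[2,5‑bis(tert‑butyldimethylsilyloxy)‑3,4‑dimethoxyphenyl]‑6,7,8‑trimethoxychroman‑4‑yl](isopinocampheyl)borane | C[C@H]1[C@H](B[C@H]3c4cc(OC)c(OC)c(OC)c4OC[C@@H]3c3cc(O[Si](C)(C)C(C)(C)C)c(OC)c(OC)c3O[Si](C)(C)C(C)(C)C)C[C@@H]2C[C@H]1C2(C)C | intermediate (not isolated)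
18 | (3S,4R)‑3‑[2,5‑bis(tert‑butyldimethylsilyloxy)‑3,4‑dimethoxyphenyl]‑6,7,8‑trimethoxychroman‑4‑ol | COc1cc2c(c(OC)c1OC)OC[C@H](c1cc(O[Si](C)(C)C(C)(C)C)c(OC)c(OC)c1O[Si](C)(C)C(C)(C)C)[C@H]2O | intermediate
19 | (3S,4R)‑3‑(2,5‑dihydroxy‑3,4‑dimethoxyphenyl)‑6,7,8‑trimethoxychroman‑4‑ol | COc1cc2c(c(OC)c1OC)OC[C@H](c1cc(O)c(OC)c(OC)c1O)[C@H]2O | target

**Totals**
Total steps: 8. Longest linear sequence: 6 (steps 1, 2, 3, 6, 7, 8); steps 4 and 5 form the second branch.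

**Steps most likely to fail, with fallbacks**

Step 3. The one‑flask cascade is untested for a 2‑bromoallyl side chain: the Moore step may give some cyclopentenedione, and the quinone methide may oligomerise before it electrocyclises. The fallback builds the bromochromene by a propargyl ether Claisen route and sets out from quinone 10. Dithionite reduction gives 2,3‑dimethoxybenzene‑1,4‑diol F1, and mono‑O‑methylation (MeI 1 equiv, K2CO3) gives 2,3,4‑trimethoxyphenol F2. Propargyl bromide/K2CO3 then gives 1,2,3‑trimethoxy‑4‑(prop‑2‑yn‑1‑yloxy)benzene F3, and thermal Claisen rearrangement/[1,5]‑H shift/oxa‑6π closure (PhNEt2, 200 °C) gives 6,7,8‑trimethoxy‑2H‑chromene F4. Bromine addition gives rac‑trans‑3,4‑dibromo‑6,7,8‑trimethoxychromane F5, and DBU elimination returns to the route at 9.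

Step 6. The aryl boronate is hindered and electron‑rich, so it may protodeboronate, and the aryl silyl ethers may be lost to the base. The fallback reverses polarity and couples at the quinone oxidation level, setting out from 9. Miyaura borylation gives 4,4,5,5‑tetramethyl‑2‑(6,7,8‑trimethoxy‑2H‑chromen‑3‑yl)‑1,3,2‑dioxaborolane F6. Suzuki coupling with the unhindered, electron‑poor bromoquinone 12 (Pd(dppf)Cl2, CsF) gives 2,3‑dimethoxy‑5‑(6,7,8‑trimethoxy‑2H‑chromen‑3‑yl)‑1,4‑benzoquinone F7. Dithionite gives 2,3‑dimethoxy‑5‑(6,7,8‑trimethoxy‑2H‑chromen‑3‑yl)benzene‑1,4‑diol F8, and silylation under non‑acidic conditions (TBSCl, imidazole) returns to the route at 16.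

Step 7. The sense and level of induction by IpcBH2 on this hindered, benzo‑fused alkene rest on analogy, and the reaction may be slow. The fallback is racemic hydroboration followed by resolution, setting out from 16. BH3·THF then NaBO3 gives rac‑(3S*,4R*)‑3‑[2,5‑bis(tert‑butyldimethylsilyloxy)‑3,4‑dimethoxyphenyl]‑6,7,8‑trimethoxychroman‑4‑ol F9. Esterification with (S)‑O‑methylmandelic acid (DCC, DMAP) gives the (3S,4R)‑chromanyl (S)‑2‑methoxy‑2‑phenylacetate F10 and the (3R,4S)‑chromanyl (S)‑2‑methoxy‑2‑phenylacetate F11, which are separated by chromatography (F11 is discarded). DIBAL‑H cleavage of F10 at −78 °C returns to the route at 18.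

**Further compounds**
F1 | step 3 | 2,3‑dimethoxybenzene‑1,4‑diol | COc1c(O)ccc(O)c1OC
F2 | step 3 | 2,3,4‑trimethoxyphenol | COc1ccc(O)c(OC)c1OC
F3 | step 3 | 1,2,3‑trimethoxy‑4‑(prop‑2‑yn‑1‑yloxy)benzene | COc1ccc(OCC#C)c(OC)c1OC
F4 | step 3 | 6,7,8‑trimethoxy‑2H‑chromene | COc1cc2C=CCOc2c(OC)c1OC
F5 | step 3 | rac‑trans‑3,4‑dibromo‑6,7,8‑trimethoxychromane | COc1cc2c(c(OC)c1OC)OC[C@H](Br)[C@H]2Br
F6 | step 6 | 4,4,5,5‑tetramethyl‑2‑(6,7,8‑trimethoxy‑2H‑chromen‑3‑yl)‑1,3,2‑dioxaborolane | COc1cc2C=C(B3OC(C)(C)C(C)(C)O3)COc2c(OC)c1OC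
F7 | step 6 | 2,3‑dimethoxy‑5‑(6,7,8‑trimethoxy‑2H‑chromen‑3‑yl)‑1,4‑benzoquinone | COC1=C(OC)C(=O)C(C2=Cc3cc(OC)c(OC)c(OC)c3OC2)=CC1=O
F8 | step 6 | 2,3‑dimethoxy‑5‑(6,7,8‑trimethoxy‑2H‑chromen‑3‑yl)benzene‑1,4‑diol | COc1c(O)cc(C2=Cc3cc(OC)c(OC)c(OC)c3OC2)c(O)c1OC
F9 | step 7 | rac‑(3S*,4R*)‑3‑[2,5‑bis(tert‑butyldimethylsilyloxy)‑3,4‑dimethoxyphenyl]‑6,7,8‑trimethoxychroman‑4‑ol (racemate, relative configuration shown) | COc1cc2c(c(OC)c1OC)OC[C@H](c1cc(O[Si](C)(C)C(C)(C)C)c(OC)c(OC)c1O[Si](C)(C)C(C)(C)C)[C@H]2O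
F10 | step 7 | (3S,4R)‑3‑[2,5‑bis(tert‑butyldimethylsilyloxy)‑3,4‑dimethoxyphenyl]‑6,7,8‑trimethoxychroman‑4‑yl (S)‑2‑methoxy‑2‑phenylacetate | COc1cc2c(c(OC)c1OC)OC[C@H](c1cc(O[Si](C)(C)C(C)(C)C)c(OC)c(OC)c1O[Si](C)(C)C(C)(C)C)[C@H]2OC(=O)[C@@H](OC)c1ccccc1
F11 | step 7 | (3R,4S)‑3‑[2,5‑bis(tert‑butyldimethylsilyloxy)‑3,4‑dimethoxyphenyl]‑6,7,8‑trimethoxychroman‑4‑yl (S)‑2‑methoxy‑2‑phenylacetate | COc1cc2c(c(OC)c1OC)OC[C@@H](c1cc(O[Si](C)(C)C(C)(C)C)c(OC)c(OC)c1O[Si](C)(C)C(C)(C)C)[C@@H]2OC(=O)[C@@H](OC)c1ccccc1
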